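The constants were set for the occasion, and the outcome is calculated.

The solid substrate feeds starting material into a solution where second and third substrate compete with it for one reagent.

    solid substrate ⇌ starting material, rate k1*(cs1 - [starting material]) while solid is left; crystals form when [starting material] > cs1 (cs1 = 0.12 M, k1 = 0.028 min⁻¹)
    starting material + reagent → target (k2 = 0.11 M⁻¹ min⁻¹, Ea2 = 79.0 kJ mol⁻¹)
    second substrate + reagent → second product (k3 = 0.015 M⁻¹ min⁻¹, Ea3 = 84.0 kJ mol⁻¹)
    third substrate + reagent → third product (k4 = 0.020 M⁻¹ min⁻¹, Ea4 = 67.0 kJ mol⁻¹)
    (constants at 90 °C)

| setting | beta | gamma | theta | delta |
|---|---|---|---|---|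
| solid substrate | 0.18 M | 0.18 M | 0.18 M | 0.18 M |
| reagent | 0.450 M | 0.450 M | 0.450 M | 0.450 M |
| second substrate | 0.180 M | 0.180 M | 0.180 M | 0.180 M |
| third substrate | 0.360 M | 0.360 M | 0.360 M | 0.360 M |
| temperature | 120 °C |  | 150 °C | 90 °C |
| time | 1.0 h | 1.0 h | 1.0 h | 1.0 h |
| remark |  | at 150 °C until 20 min, from then on at 90 °C |  |  |

- solid, in amounts per volume of the solution: solid substrate
- the constants hold at 90 °C; other temperatures follow from the activation energies
- at the start none of the solid substrate is in solution
- what has only dissolved of solid substrate counts as not reacted

1. the best flask by amount of target, in percent of the solid substrate charged; "all alike" if 1.5 percentage points covers them all (beta / gamma / theta / delta / all alike)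
2. amount of target at the end, in percent of the solid substrate charged, beta
3. amount of target at the end, in percent of the solid substrate charged, gamma
4. amount of target at the end, in percent of the solid substrate charged, theta
5. amount of target at the end, in percent of the solid substrate charged, delta

Gamma and theta look nearly the same: both stand at 150 °C until 20 min, and then gamma drops to 90 °C.

Both side steps carry the reagent in their rate, so their substrates decay with the same time integral of reagent. Integrating gives a closed rule: the logarithm of the surviving fraction of second substrate equals a selectivity factor times that of third substrate. At 150 °C this factor, k3/k4 corrected by the activation energies, is 1.67.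

At the start of the hot stage the side steps use reagent at 0.138 M min⁻¹, far faster than dissolving can supply starting material, at most 0.00336 M min⁻¹. As a trial of my own, third substrate falls to a third of its charge. Second substrate then falls to 16.0 %, and the side steps have taken 0.391 M of reagent.

The charge minus that take is 0.0589 M; this is the reagent reserve, the reagent that the target can still get. The trial is fair because full dissolving delivers that amount in 17.5 min, less than the hot stage of 20 min. Reagent is then the limiting reagent, and the reserve gives a rough estimate of 32.7 % target, in percent of the solid substrate charged, for gamma and for theta; it rests on the trial value and is no bound. Theta spends its reserve hot. Gamma finishes at 90 °C, where step 2 runs 41 times slower, so my reckoning places gamma below theta. It gives no figure for beta or delta.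

The forecast names beta as best and holds that “the side reactions use up the reagent within about 20 minutes”.

| Flask | Forecast | Simulation |
|---|---|---|
| beta | 58 % | 58.3 % |
| gamma | 29 % | 27.4 % |
| theta | 31 % | 31.4 % |
| delta | 52 % | 42.9 % |

The best flask is beta, and the forecast parts from the simulation on delta. Theta ends 1.3 percentage points below that estimate, with reagent at 0 %. Gamma ends at 27.4 % with 2.9 % of its reagent unspent, and reaches 33.2 % after 10.0 h. The neighbour is gamma charged with 0.045 M of solid substrate, and its side products stand at 0.150 M and 0.239 M, as in gamma. The reserve is now 1.31 times that charge. That flask gives 91.2 % target, with 8.84 % as starting material and 4.42 % of the reagent left.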